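**Retrosynthetic overview**

1. The target 26 is a guai-4-en-3-one diester. The O11 acetate and the O8 methacrylate are put on last, after opening an acetonide that bridges O8 and O11.
2. The C10–H and C1–H bonds come from the 1(10),4-dien-3-one 21, by vinylogous hydride delivery to C10 followed by equilibrating protonation at C1.
3. The plan rests on the 2-methylcyclopent-2-enone ring (C1–C5; C3 ketone, C4 methyl, C4=C5) fused through the C1–C5 bond to the seven-membered carbocycle (C1, C5, C6, C7, C8, C9, C10), whose methyl-bearing C10 sits next to C1. C3 is read as carbon monoxide, C4/C5 as a methyl alkyne and C10/C1/C2 as an allene, so the five-membered and the seven-membered ring form in the same step from the open-chain allenyne 19.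
4. Allenyne 19 comes from a propargylic mesylate by SN2′ methylation (C10 methyl and allene). The C9–C10 bond comes from a C9 triflate and a silyl-protected propargyl acetylide.
5. C7 and C8 come from an oxazolidinone syn aldol of the hex-4-ynoyl imide with a silyloxyacetaldehyde. The C11 dimethylcarbinol comes from MeMgBr addition to the derived ester.

Key step: step 12

Remark: guaiane numbering is used for the carbon atoms throughout. The target is read as (1R,7S,8R,10S), with H1, the C10 methyl, O8 and C11 on one face. The C8 descriptor is S while C9 bears oxygen (compounds 7–13) and R afterwards, without any change at the centre.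

**Route**

Step 1
Reactants: 1 hex-4-ynoic acid; 2 (S)-4-benzyl-1,3-oxazolidin-2-one
Product: 4 (S)-4-benzyl-3-(hex-4-ynoyl)-1,3-oxazolidin-2-one, via mixed pivalic anhydride 3 (not isolated)
Conditions: PivCl, Et3N, THF, −20 °C; then 2, LiCl, −20 °C → rt
Reagents that add atoms: none
Why: N-acylation of the LiCl-activated oxazolidinone by the mixed pivalic anhydride is the standard loading of this auxiliary, the tert-butyl group steering attack to the hexynoyl carbonyl, and no stereocenter is touched.

Step 2
Reactants: 4 (S)-4-benzyl-3-(hex-4-ynoyl)-1,3-oxazolidin-2-one; 5 (tert-butyldimethylsilyloxy)acetaldehyde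
Product: 8 (4S)-4-benzyl-3-[(2S,3S)-2-(but-2-yn-1-yl)-4-[(tert-butyldimethylsilyl)oxy]-3-hydroxybutanoyl]-1,3-oxazolidin-2-one, via Z-dibutylboron enolate 6 (not isolated), via dibutylboron aldolate 7 (not isolated)
Conditions: Bu2BOTf, i-Pr2NEt, CH2Cl2, −78 → 0 °C; 5, −78 → 0 °C; then pH 7 buffer, MeOH, 30 % H2O2, 0 °C
Reagents that add atoms: none
Why: In this oxazolidinone (Evans) syn aldol the Z boron enolate reacts through a chair Zimmerman–Traxler transition state in which the benzyl group of the (S)-auxiliary blocks one enolate face, so C7 and C8 are set together with the 2,3-syn relationship (2S,3S) that becomes the cis O8/C11 pair of the target.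

Step 3
Reactants: 8 the syn aldol imide
Product: 9 methyl (2S,3S)-2-(but-2-yn-1-yl)-4-[(tert-butyldimethylsilyl)oxy]-3-hydroxybutanoate
Conditions: MeMgBr, MeOH, CH2Cl2, 0 °C (MeOMgBr formed in the flask)
Reagents that add atoms: methanol (delivered as MeOMgBr), CO
Why: Transesterification with bromomagnesium methoxide attacks the exocyclic imide carbonyl held in a magnesium chelate and releases the auxiliary under conditions too mild for retro-aldol cleavage or epimerization of C7.

Step 4
Reactants: 9 the β-hydroxy methyl ester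
Product: 10 (2S,3S)-3-(but-2-yn-1-yl)-1-[(tert-butyldimethylsilyl)oxy]-4-methylpentane-2,4-diol
Conditions: MeMgBr (5 equiv), THF, 0 °C → rt; aq. NH4Cl
Reagents that add atoms: methylmagnesium bromide, C[Mg]Br
Why: Double Grignard addition to the methyl ester builds the C11 dimethylcarbinol, the O8 magnesium alkoxide formed first shielding the α-proton at C7 from enolization.

Step 5
Reactants: 10 the O9-silylated 8,11-diol
Product: 11 tert-butyl{[(4S,5S)-5-(but-2-yn-1-yl)-2,2,6,6-tetramethyl-1,3-dioxan-4-yl]methoxy}dimethylsilane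
Conditions: 2-methoxypropene, PPTS (cat.), CH2Cl2, 0 °C
Reagents that add atoms: 2-methoxypropene, C=C(C)OC
Why: Acid-catalysed transacetalization with the enol ether ties O8 and O11 into the 1,3-dioxane under kinetic conditions, PPTS being mild enough to keep the primary silyl ether so that no O8/O9 dioxolane can form.

Step 6
Reactants: 11 the silyl ether acetonide
Product: 12 [(4S,5S)-5-(but-2-yn-1-yl)-2,2,6,6-tetramethyl-1,3-dioxan-4-yl]methanol
Conditions: Bu4NF, THF, 0 °C → rt
Reagents that add atoms: none
Why: Fluoride-driven desilylation frees the C9 hydroxyl under basic conditions that neither move the acetonide nor affect the alkyne, which a hydrogenolytic ether cleavage would reduce.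

Step 7
Reactants: 12 the C9 alcohol
Product: 13 [(4S,5S)-5-(but-2-yn-1-yl)-2,2,6,6-tetramethyl-1,3-dioxan-4-yl]methyl trifluoromethanesulfonate
Conditions: Tf2O, 2,6-lutidine, CH2Cl2, −78 °C; used crude
Reagents that add atoms: trifluoromethanesulfonic anhydride, O=S(=O)(OS(=O)(=O)C(F)(F)F)C(F)(F)F
Why: Sulfonylation of the primary alcohol with triflic anhydride under lutidine buffering gives the most reactive C9 leaving group available for a β-branched and β-oxygenated carbon.

Step 8
Reactants: 13 the C9 triflate; 14 tert-butyldimethyl(prop-2-yn-1-yloxy)silane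
Product: 16 tert-butyl({4-[(4R,5S)-5-(but-2-yn-1-yl)-2,2,6,6-tetramethyl-1,3-dioxan-4-yl]but-2-yn-1-yl}oxy)dimethylsilane, via lithium acetylide 15 (not isolated)
Conditions: 14, n-BuLi, THF, −78 °C; then 13, DMPU, −78 → −20 °C
Reagents that add atoms: none
Why: SN2 alkylation of the lithium acetylide by the primary triflate in THF/DMPU forms the C9–C10 bond at low temperature where elimination and acetal participation are slow, and C8 next to the reacting carbon is not involved.

Step 9
Reactants: 16 the silyl-protected diyne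
Product: 17 4-[(4R,5S)-5-(but-2-yn-1-yl)-2,2,6,6-tetramethyl-1,3-dioxan-4-yl]but-2-yn-1-ol
Conditions: Bu4NF, THF, 0 °C
Reagents that add atoms: none
Why: Fluoride desilylation of the propargylic silyl ether proceeds with the acetonide and both alkynes inert to Bu4NF.

Step 10
Reactants: 17 the propargylic alcohol
Product: 18 4-[(4R,5S)-5-(but-2-yn-1-yl)-2,2,6,6-tetramethyl-1,3-dioxan-4-yl]but-2-yn-1-yl methanesulfonate
Conditions: MsCl, Et3N, CH2Cl2, −20 °C; used crude
Reagents that add atoms: methanesulfonyl chloride, CS(=O)(=O)Cl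
Why: Mesylation turns the propargylic hydroxyl into the leaving group required for the allene-forming substitution.

Step 11
Reactants: 18 the propargylic mesylate
Product: 19 (4R,5S)-5-(but-2-yn-1-yl)-2,2,6,6-tetramethyl-4-(2-methylbuta-2,3-dien-1-yl)-1,3-dioxane
Conditions: MeMgBr, CuBr·SMe2, LiBr, THF, −40 → 0 °C
Reagents that add atoms: methylmagnesium bromide, C[Mg]Br
Why: Anti SN2′ substitution of the propargylic mesylate by methylcopper delivers the methyl group to C10 and expels mesylate from C2 to give the 1,1-disubstituted allene, while the C4≡C5 alkyne has no leaving group and stays untouched.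

Step 12
Reactants: 19 the allenyne acetonide; 20 carbon monoxide
Product: 21 (7S,8R)-8,11-(isopropylidenedioxy)guaia-1(10),4-dien-3-one (tricyclic: cyclopentenone, cycloheptene and 1,3-dioxane)
Conditions: [Rh(CO)2Cl]2 (5 mol %), CO (1 atm), toluene (0.02 M), 90 °C
Reagents that add atoms: none
Why: [Rh(CO)2Cl]2 opens under CO to a monovalent rhodium carbonyl that takes up the C4≡C5 alkyne and the terminal C1=C2 π bond of the allene, couples C5 with the central allene carbon C1 to a rhodacyclopentene (Rh, C4, C5, C1, C2), inserts CO into the Rh–C2 bond and releases the ketone C3 by C–C reductive elimination at C4. The closest known reaction type is the rhodium-catalysed allenic Pauson–Khand (carbonylative [2+2+1]) cyclization of tethered allenynes at the distal allene bond, which is established for four-atom tethers and gives bicyclo[5.3.0]deca-1,7-dien-9-ones. The seven-membered ring (C1, C5, C6, C7, C8, C9, C10) closes in the oxidative C1–C5 coupling and keeps C1=C10 as a ring double bond exocyclic to the five-membered ring, and the five-membered ring (C1–C5) closes in the CO insertion and reductive elimination that form C2–C3 and C3–C4. No stereocenter is formed, since C1, C4, C5 and C10 all end sp2 and C7 and C8 are only carried through. The step needs the distal C1=C2 bond to react and not the proximal C10=C1 bond, which would give a six-membered ring with an α-methylene ketone, and this is secured by the known preference of the rhodium carbonyl chloride catalyst for the distal bond and by the methyl and C9 substituents that crowd C10. Ring closure is helped by the linear sp carbon C1, by the cis C6 and C9 arms on the dioxane and by high dilution, and the unsubstituted C2 terminus offers no β-hydrogen for diversion to a cross-conjugated triene.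

Step 13
Reactants: 21 the dienone acetonide
Product: 23 (1R,7S,8R,10S)-8,11-(isopropylidenedioxy)guai-4-en-3-one, via silyl dienol ether 22 (not isolated)
Conditions: Cu(OAc)2·H2O (5 mol %), 1,2-bis(diphenylphosphino)benzene (5 mol %), PhMe2SiH (2 equiv), toluene, rt; then NaOMe (0.2 equiv), MeOH, rt
Reagents that add atoms: none
Why: Conjugate reduction by a bisphosphine copper hydride in its vinylogous (1,6) mode should deliver hydride to the exocyclic δ-carbon C10 from the α face, opposite the cis-fused dioxane with O8, C11 and their methyl groups, which sets C10 (S), and methoxide then frees the dienolate and equilibrates it by γ-protonation at C1 to the conjugated 4-en-3-one with H1 trans to H10 (C1 R), the arrangement that keeps the C10 methyl and C2 trans across the C1–C10 bond.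

Step 14
Reactants: 23 the enone acetonide
Product: 24 (1R,7S,8R,10S)-8,11-dihydroxyguai-4-en-3-one
Conditions: AcOH/H2O/THF (3:1:1), 40 °C
Reagents that add atoms: none
Why: Acid-catalysed acetal hydrolysis is easy for this tetramethyl-1,3-dioxane, which must adopt a twist conformation, under conditions too mild to dehydrate the C11 carbinol.

Step 15
Reactants: 24 the 8,11-diol
Product: 25 (1R,7S,8R,10S)-11-hydroxy-3-oxoguai-4-en-8-yl 2-methylprop-2-enoate
Conditions: methacrylic anhydride, Et3N, DMAP (cat.), BHT (trace), CH2Cl2, 0 °C → rt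
Reagents that add atoms: methacrylic anhydride, C=C(C)C(=O)OC(=O)C(C)=C
Why: DMAP-catalysed acylation (Steglich type) is far faster at the secondary C8 hydroxyl than at the tertiary C11 hydroxyl, so the methacrylate goes on O8 only.

Step 16
Reactants: 25 the 8-methacrylate 11-alcohol
Product: 26 (1R,7S,8R,10S)-11-acetoxy-3-oxoguai-4-en-8-yl 2-methylprop-2-enoate (CNP0318307.1)
Conditions: Ac2O, DMAP (1 equiv), Et3N, BHT (trace), CH2Cl2, 40 °C
Reagents that add atoms: acetic anhydride, CC(=O)OC(C)=O
Why: DMAP-mediated acylation through the N-acetylpyridinium ion is the standard way to esterify a tertiary alcohol, and it leaves the enone, the methacrylate and the already equilibrated C1 centre as they are.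

**Compound list**

1 | hex-4-ynoic acid | CC#CCCC(=O)O | starting material
2 | (S)-4-benzyl-1,3-oxazolidin-2-one | O=C1N[C@@H](Cc2ccccc2)CO1 | starting material
3 | hex-4-ynoic pivalic anhydride | CC#CCCC(=O)OC(=O)C(C)(C)C | intermediate
4 | (S)-4-benzyl-3-(hex-4-ynoyl)-1,3-oxazolidin-2-one | CC#CCCC(=O)N1[C@@H](Cc2ccccc2)COC1=O | intermediate
5 | (tert-butyldimethylsilyloxy)acetaldehyde | CC(C)(C)[Si](C)(C)OCC=O | starting material
6 | (4S)-4-benzyl-3-[(1Z)-1-[(dibutylboranyl)oxy]hex-1-en-4-yn-1-yl]-1,3-oxazolidin-2-one | CC#CC/C=C(\OB(CCCC)CCCC)N1[C@@H](Cc2ccccc2)COC1=O | intermediate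
7 | (4S)-4-benzyl-3-[(2S,3S)-2-(but-2-yn-1-yl)-4-[(tert-butyldimethylsilyl)oxy]-3-[(dibutylboranyl)oxy]butanoyl]-1,3-oxazolidin-2-one | CC#CC[C@H](C(=O)N1[C@@H](Cc2ccccc2)COC1=O)[C@@H](CO[Si](C)(C)C(C)(C)C)OB(CCCC)CCCC | intermediate
8 | (4S)-4-benzyl-3-[(2S,3S)-2-(but-2-yn-1-yl)-4-[(tert-butyldimethylsilyl)oxy]-3-hydroxybutanoyl]-1,3-oxazolidin-2-one | CC#CC[C@H](C(=O)N1[C@@H](Cc2ccccc2)COC1=O)[C@H](O)CO[Si](C)(C)C(C)(C)C | intermediate
9 | methyl (2S,3S)-2-(but-2-yn-1-yl)-4-[(tert-butyldimethylsilyl)oxy]-3-hydroxybutanoate | CC#CC[C@H](C(=O)OC)[C@H](O)CO[Si](C)(C)C(C)(C)C | intermediate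
10 | (2S,3S)-3-(but-2-yn-1-yl)-1-[(tert-butyldimethylsilyl)oxy]-4-methylpentane-2,4-diol | CC#CC[C@H](C(C)(C)O)[C@H](O)CO[Si](C)(C)C(C)(C)C | intermediate
11 | tert-butyl{[(4S,5S)-5-(but-2-yn-1-yl)-2,2,6,6-tetramethyl-1,3-dioxan-4-yl]methoxy}dimethylsilane | CC#CC[C@H]1[C@@H](CO[Si](C)(C)C(C)(C)C)OC(C)(C)OC1(C)C | intermediate
12 | [(4S,5S)-5-(but-2-yn-1-yl)-2,2,6,6-tetramethyl-1,3-dioxan-4-yl]methanol | CC#CC[C@H]1[C@@H](CO)OC(C)(C)OC1(C)C | intermediate
13 | [(4S,5S)-5-(but-2-yn-1-yl)-2,2,6,6-tetramethyl-1,3-dioxan-4-yl]methyl trifluoromethanesulfonate | CC#CC[C@H]1[C@@H](COS(=O)(=O)C(F)(F)F)OC(C)(C)OC1(C)C | intermediate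
14 | tert-butyldimethyl(prop-2-yn-1-yloxy)silane | C#CCO[Si](C)(C)C(C)(C)C | starting material
15 | lithium 3-[(tert-butyldimethylsilyl)oxy]prop-1-yn-1-ide | [Li]C#CCO[Si](C)(C)C(C)(C)C | intermediate
16 | tert-butyl({4-[(4R,5S)-5-(but-2-yn-1-yl)-2,2,6,6-tetramethyl-1,3-dioxan-4-yl]but-2-yn-1-yl}oxy)dimethylsilane | CC#CC[C@H]1[C@@H](CC#CCO[Si](C)(C)C(C)(C)C)OC(C)(C)OC1(C)C | intermediate
17 | 4-[(4R,5S)-5-(but-2-yn-1-yl)-2,2,6,6-tetramethyl-1,3-dioxan-4-yl]but-2-yn-1-ol | CC#CC[C@H]1[C@@H](CC#CCO)OC(C)(C)OC1(C)C | intermediate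
18 | 4-[(4R,5S)-5-(but-2-yn-1-yl)-2,2,6,6-tetramethyl-1,3-dioxan-4-yl]but-2-yn-1-yl methanesulfonate | CC#CC[C@H]1[C@@H](CC#CCOS(C)(=O)=O)OC(C)(C)OC1(C)C | intermediate
19 | (4R,5S)-5-(but-2-yn-1-yl)-2,2,6,6-tetramethyl-4-(2-methylbuta-2,3-dien-1-yl)-1,3-dioxane | CC#CC[C@H]1[C@@H](CC(C)=C=C)OC(C)(C)OC1(C)C | intermediate
20 | carbon monoxide | [C-]#[O+] | starting material
21 | (7S,8R)-8,11-(isopropylidenedioxy)guaia-1(10),4-dien-3-one | CC1(C)O[C@@H]2CC(C)=C3CC(=O)C(C)=C3C[C@@H]2C(C)(C)O1 | intermediate
22 | (7S,8R,10S)-3-[(dimethylphenylsilyl)oxy]-8,11-(isopropylidenedioxy)guaia-1(5),3-diene | CC1(C)O[C@@H]2C[C@H](C)C3=C(C(C)=C(O[Si](C)(C)c4ccccc4)C3)C[C@@H]2C(C)(C)O1 | intermediate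
23 | (1R,7S,8R,10S)-8,11-(isopropylidenedioxy)guai-4-en-3-one | CC1(C)O[C@@H]2C[C@H](C)[C@H]3CC(=O)C(C)=C3C[C@@H]2C(C)(C)O1 | intermediate
24 | (1R,7S,8R,10S)-8,11-dihydroxyguai-4-en-3-one | O[C@@H]1C[C@H](C)[C@H]2CC(=O)C(C)=C2C[C@@H]1C(C)(C)O | intermediate
25 | (1R,7S,8R,10S)-11-hydroxy-3-oxoguai-4-en-8-yl 2-methylprop-2-enoate | C=C(C)C(=O)O[C@@H]1C[C@H](C)[C@H]2CC(=O)C(C)=C2C[C@@H]1C(C)(C)O | intermediate
26 | (1R,7S,8R,10S)-11-acetoxy-3-oxoguai-4-en-8-yl 2-methylprop-2-enoate | C=C(C)C(=O)O[C@@H]1C[C@H](C)[C@H]2CC(=O)C(C)=C2C[C@@H]1C(C)(C)OC(C)=O | target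

**Step count and risks**

Total step count: 16. Longest linear sequence: 16 steps (from 1 and 2 to 26).

Steps most likely to fail:

1. Step 12. Closure to the seven-membered rhodacycle may be too slow, so that allene oligomerization or reaction at the proximal allene bond takes over. The fallback sets out from 17 and returns at 21; it uses a sulfonyl-activated allene and brings in the C10 methyl only after ring closure. Alcohol 17 with PhSCl and Et3N (THF, −78 °C) should give a propargyl sulfenate that rearranges by [2,3]-sigmatropic shift to the allenyl sulfoxide (4R,5S)-5-(but-2-yn-1-yl)-2,2,6,6-tetramethyl-4-[2-(phenylsulfinyl)buta-2,3-dien-1-yl]-1,3-dioxane F1. Oxidation with mCPBA (CH2Cl2, 0 °C) should give the allenyl sulfone (4R,5S)-5-(but-2-yn-1-yl)-2,2,6,6-tetramethyl-4-[2-(phenylsulfonyl)buta-2,3-dien-1-yl]-1,3-dioxane F2. Sulfonyl allenes of this kind are an established substrate class for carbonylative closure with monovalent rhodium at the distal bond, so [Rh(CO)2Cl]2 under CO in refluxing toluene should give (7S,8R)-8,11-(isopropylidenedioxy)-10-(phenylsulfonyl)-14-norguaia-1(10),4-dien-3-one F3. Me2CuLi (THF, −78 °C) should then exchange the sulfonyl group for methyl by 1,6-addition and loss of sulfinate, giving 21.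

2. Step 13. Hydride may be transferred to the ring-fusion carbon C5 (1,4 mode), or the fully substituted C10 may resist the copper hydride. The fallback sets out from 21 and returns at 23; it uses heterogeneous hydrogenation. H2 (1 atm) over Pd/C (10 % palladium on carbon) in EtOAc at rt should add both hydrogens across C1=C10 from the α face to give the cis compound (1S,7S,8R,10S)-8,11-(isopropylidenedioxy)guai-4-en-3-one F4. NaOMe in MeOH at rt should then epimerize C1 through the dienolate to 23.

3. Step 16. Acylation of the hindered tertiary C11 hydroxyl beside the C8 ester may be sluggish, and forcing it may cause elimination at C11 or polymerization of the methacrylate. The fallback sets out from 24 and returns at 26; it reverses the order of the two acylations. TESCl and imidazole (DMF, 0 °C) should silylate only O8 of 24 to give (1R,7S,8R,10S)-11-hydroxy-8-(triethylsilyloxy)guai-4-en-3-one F5. Ac2O, DMAP and Et3N at 60 °C, with no methacrylate present, should give (1R,7S,8R,10S)-11-acetoxy-8-(triethylsilyloxy)guai-4-en-3-one F6. HF·pyridine (THF, 0 °C) should free O8 to give (1R,7S,8R,10S)-11-acetoxy-8-hydroxyguai-4-en-3-one F7. Methacrylic anhydride, Et3N and DMAP (CH2Cl2, 0 °C) should then give 26.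

Further compounds
F1 | step 12 | (4R,5S)-5-(but-2-yn-1-yl)-2,2,6,6-tetramethyl-4-[2-(phenylsulfinyl)buta-2,3-dien-1-yl]-1,3-dioxane (mixture at sulfur) | CC#CC[C@H]1[C@@H](CC(=C=C)S(=O)c2ccccc2)OC(C)(C)OC1(C)C
F2 | step 12 | (4R,5S)-5-(but-2-yn-1-yl)-2,2,6,6-tetramethyl-4-[2-(phenylsulfonyl)buta-2,3-dien-1-yl]-1,3-dioxane | CC#CC[C@H]1[C@@H](CC(=C=C)S(=O)(=O)c2ccccc2)OC(C)(C)OC1(C)C
F3 | step 12 | (7S,8R)-8,11-(isopropylidenedioxy)-10-(phenylsulfonyl)-14-norguaia-1(10),4-dien-3-one | CC1(C)O[C@@H]2CC(S(=O)(=O)c4ccccc4)=C3CC(=O)C(C)=C3C[C@@H]2C(C)(C)O1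
F4 | step 13 | (1S,7S,8R,10S)-8,11-(isopropylidenedioxy)guai-4-en-3-one | CC1(C)O[C@@H]2C[C@H](C)[C@@H]3CC(=O)C(C)=C3C[C@@H]2C(C)(C)O1
F5 | step 16 | (1R,7S,8R,10S)-11-hydroxy-8-(triethylsilyloxy)guai-4-en-3-one | CC[Si](CC)(CC)O[C@@H]1C[C@H](C)[C@H]2CC(=O)C(C)=C2C[C@@H]1C(C)(C)O
F6 | step 16 | (1R,7S,8R,10S)-11-acetoxy-8-(triethylsilyloxy)guai-4-en-3-one | CC[Si](CC)(CC)O[C@@H]1C[C@H](C)[C@H]2CC(=O)C(C)=C2C[C@@H]1C(C)(C)OC(C)=O
F7 | step 16 | (1R,7S,8R,10S)-11-acetoxy-8-hydroxyguai-4-en-3-one | O[C@@H]1C[C@H](C)[C@H]2CC(=O)C(C)=C2C[C@@H]1C(C)(C)OC(C)=O
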